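C-numbers are heavy-atom positions in the target SMILES. Retrosynthesis: the C3 ketone goes back to a silyl-protected carbinol, the ring diene to a C16 carbinol (1,4-dehydration), and the pyrone to a C19 aldehyde (aldol at C19–C28, lactonisation, O-methylation). The C8–C9 bond then goes back to an enol triflate coupling, C7–C8 to an alkyllithium plus a lactone, and C10–C11 with C16–C17 to a Diels–Alder reaction.
Enabling feature: in the ring C10–C11–C13–C14–C16–C17, carbons C10 and C17 carry their carbon arms C8 and C19 on the same face, with the C17 methyl trans to C8. That is the imprint of a ring-locked Z dienophile C17(CH3)=C10H added across a C11–C13–C14–C16 diene.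
Forward: silyloxydiene 2 and menthyloxybutenolide 6 close the only carbocycle (step 4). Reduction and relactonisation make C8 the acyl carbon, the C1–C7 chain arrives as an organolithium and the C8 methyl by cross-coupling. The pyrone ring is then grown on C19, and the ring diene and the C3 ketone are unveiled last.
Stereochemistry: C10 and C17 come from the acetal stereocentre of 6 (diene anti to the (+)-menthyloxy group) and the cis-locked dienophile. C5 comes from an Evans syn-aldol, and the E geometry of C7=C8 from a Z enol triflate coupled with retention.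

Key step: step 4

Remark: the 5S acetal epimer 6 is assumed to be separable from its 5R epimer, which would be recycled by acid equilibration.

Step 1
Reactants: 1 (E)-2-methylpent-2-enal
Product: 2 (1E,3E)-triethyl[(2-methylpenta-1,3-dien-1-yl)oxy]silane
Conditions: Et3SiOTf, Et3N, Et2O, 0 °C → rt
Reagents that add atoms: triethylsilyl trifluoromethanesulfonate, CC[Si](CC)(CC)OS(=O)(=O)C(F)(F)F
Why: O-silylation of the enal and γ-deprotonation by the amine (silyl dienol ether formation from an α,β-unsaturated aldehyde) should give the diene, the s-trans enal leading to the 1E and the less strained propenyl terminus to the 3E geometry.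

Step 2
Reactants: 3 3-methylfuran-2-carboxylic acid
Product: 4 5-hydroxy-3-methylfuran-2(5H)-one (racemic hemiacetal)
Conditions: O2, hν (visible), 5,10,15,20-tetraphenylporphyrin (cat.), CH2Cl2, 0 °C
Reagents that add atoms: dioxygen, O=O
Why: Singlet-oxygen [4+2] cycloaddition across C2/C5 of the furan and decarboxylative opening of the endoperoxide (photooxygenation of a 2-furoic acid) should give the γ-hydroxybutenolide with the methyl group α to the carbonyl.

Step 3
Reactants: 4 5-hydroxy-3-methylfuran-2(5H)-one; 5 (+)-menthol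
Product: 6 (5S)-3-methyl-5-[(+)-menthyloxy]furan-2(5H)-one
Conditions: camphor-10-sulfonic acid (cat.), toluene, reflux (Dean–Stark); 5S epimer separated by crystallisation, mother liquor re-equilibrated with acid
Reagents that add atoms: none
Why: Acid-catalysed acetalisation of the cyclic hemiacetal gives both C5 epimers, which interconvert through the oxocarbenium ion, so the 5S diastereomer is obtained by separation and recycling and not by induction.

Step 4
Reactants: 2 (1E,3E)-triethyl[(2-methylpenta-1,3-dien-1-yl)oxy]silane; 6 (5S)-3-methyl-5-[(+)-menthyloxy]furan-2(5H)-one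
Product: 7 cis-fused cyclohexene lactone acetal (endo adduct; C8, C19, the C11 methyl and the C16 silyloxy group on one face, the C17 methyl on the other)
Conditions: 2 (3 equiv), 2,6-di-tert-butyl-4-methylphenol (cat.), CH2Cl2, 12 kbar, 40 °C
Reagents that add atoms: none
Why: The reaction is a concerted, asynchronous, suprafacial normal-demand [4+2] cycloaddition, the closest known type being the Diels–Alder addition of 1-silyloxydienes to 5-alkoxyfuran-2(5H)-one chiral acetals; pressure is used because the α-methyl group slows the dienophile and neither the dienol ether nor the acetal would tolerate a Lewis acid. The six-membered carbocycle closes by intermolecular cycloaddition, C10–C11 and C16–C17 forming together, so the new ring is cis-fused to the lactone. C10 and C17 are set by the acetal carbon C8 of 6, whose menthyloxy group shields one face so that the diene adds anti to it, and their cis relation is fixed by the Z geometry that the butenolide ring imposes on C17=C10. C11 and C16 follow from the E,E geometry of 2 (methyl and silyloxy cis to each other) and the endo transition state; both are erased later, so any exo component converges. The step needs regio- and facial selectivity: the silyloxy group places the largest HOMO coefficient on C11, which pairs with the β-carbon C10, and the acetal substituent secures the face.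

Step 5
Reactants: 7 cis-fused cyclohexene lactone acetal
Product: 8 cis-diol (C8 and C19 both CH2OH)
Conditions: LiAlH4, THF, 0 °C → rt
Reagents that add atoms: none
Why: Hydride reduction of the lactone carbonyl and, after collapse of the hemiacetal, of the released C8 aldehyde should give the diol and return (+)-menthol, the aldehyde being reduced faster than C10 can epimerise.

Step 6
Reactants: 8 cis-diol
Product: 10 cis-fused lactone with C8 as carbonyl carbon, via lactol 9 (not isolated)
Conditions: 2,2,6,6-tetramethylpiperidin-1-oxyl (cat.), PhI(OAc)2, CH2Cl2, rt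
Reagents that add atoms: none
Why: Oxoammonium oxidation (oxidative lactonisation of a 1,4-diol) should start at the less hindered C8 carbinol, the neopentyl C19 alcohol closing the hydroxy aldehyde to lactol 9, which is oxidised on; the cis ring fusion holds the C10 configuration.

Step 7
Reactants: 11 (S)-4-benzyl-3-propanoyl-1,3-oxazolidin-2-one; 12 propanal
Product: 14 (S)-4-benzyl-3-[(2S,3R)-3-hydroxy-2-methylpentanoyl]-1,3-oxazolidin-2-one, via boron enolate 13 (not isolated)
Conditions: Bu2BOTf, i-Pr2NEt, CH2Cl2, 0 °C; 12, −78 → 0 °C; then pH 7 buffer, MeOH, H2O2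
Reagents that add atoms: none
Why: Evans syn-aldol reaction: the Z boron enolate reacts through a closed chair transition state on the face away from the benzyl group, which sets the methyl-bearing carbon (the future C5) and the carbinol carbon (the future C3, oxidised at the end).

Step 8
Reactants: 14 (S)-4-benzyl-3-[(2S,3R)-3-hydroxy-2-methylpentanoyl]-1,3-oxazolidin-2-one
Product: 15 its triisopropylsilyl ether
Conditions: i-Pr3SiOTf, 2,6-lutidine, CH2Cl2, 0 °C → rt
Reagents that add atoms: triisopropylsilyl trifluoromethanesulfonate, CC(C)[Si](C(C)C)(C(C)C)OS(=O)(=O)C(F)(F)F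
Why: Silylation of the hindered secondary alcohol with a silyl triflate; the robust triisopropylsilyl group is chosen so that both triethylsilyl ethers can later be removed in its presence.

Step 9
Reactants: 15 silyl-protected aldol imide
Product: 16 (2R,3R)-2-methyl-3-(triisopropylsilyloxy)pentan-1-ol
Conditions: LiBH4, MeOH, THF, 0 °C
Reagents that add atoms: none
Why: Reductive cleavage of the N-acyl oxazolidinone by borohydride releases the primary alcohol and the auxiliary without touching the α-stereocentre.

Step 10
Reactants: 16 (2R,3R)-2-methyl-3-(triisopropylsilyloxy)pentan-1-ol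
Product: 17 {[(3R,4S)-5-iodo-4-methylpentan-3-yl]oxy}tri(propan-2-yl)silane
Conditions: I2, PPh3, imidazole, CH2Cl2, 0 °C → rt
Reagents that add atoms: iodine, II
Why: Appel-type iodination by SN2 displacement of the alkoxyphosphonium at the primary carbon; no stereocentre is involved.

Step 11
Reactants: 17 primary iodide; 10 cis-fused lactone
Product: 19 hydroxy ketone (C8 ketone with C19 as CH2OH; may exist as its cyclic hemiketal), via alkyllithium 18 (not isolated)
Conditions: 17, t-BuLi (2.1 equiv), Et2O, −78 °C; then 10, THF, −78 °C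
Reagents that add atoms: none
Why: Lithium–iodine exchange followed by addition of the primary alkyllithium to the lactone carbonyl forms C7–C8; the lithium hemiketal should resist a second addition at low temperature.

Step 12
Reactants: 19 hydroxy ketone
Product: 20 C19 triethylsilyl ether of the ketone
Conditions: Et3SiCl, imidazole, 4-(dimethylamino)pyridine (cat.), DMF, 0 °C → rt
Reagents that add atoms: chlorotriethylsilane, CC[Si](Cl)(CC)CC
Why: Silylation of the primary hydroxyl of the open-chain tautomer drains the hemiketal equilibrium (Curtin–Hammett situation), since the tertiary hemiketal hydroxyl is far less reactive.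

Step 13
Reactants: 20 silyl-protected ketone
Product: 22 (Z)-enol triflate (OTf cis to C5 across C8=C7), via potassium enolate 21 (not isolated)
Conditions: KN(SiMe3)2, THF, −78 °C; then PhNTf2, −78 → −20 °C
Reagents that add atoms: N-phenylbis(trifluoromethanesulfonimide), O=S(=O)(N(c1ccccc1)S(=O)(=O)C(F)(F)F)C(F)(F)F
Why: Kinetic enolisation should occur at the C7 methylene and not at the flanked tertiary C10–H, and allylic 1,3-strain between the ring carbon and the branched C5 should favour the Z(O) enolate, which O-sulfonylation traps (enol triflate formation); this geometry becomes the E alkene of the target.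

Step 14
Reactants: 22 (Z)-enol triflate
Product: 23 (E)-trisubstituted alkene (C8 methyl installed; C16 and C19 triethylsilyl ethers, C3 triisopropylsilyl ether)
Conditions: Me2Zn, Pd(PPh3)4 (5 mol %), THF, 0 → 45 °C
Reagents that add atoms: dimethylzinc, C[Zn]C
Why: Negishi cross-coupling of an alkenyl triflate proceeds with retention of the double-bond geometry, so the methyl group replaces the triflate cis to C5.

Step 15
Reactants: 23 (E)-trisubstituted alkene
Product: 24 primary alcohol at C19
Conditions: pyridinium p-toluenesulfonate (cat.), MeOH/CH2Cl2, 0 °C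
Reagents that add atoms: none
Why: Acid-catalysed methanolysis should remove the primary triethylsilyl ether much faster than the flanked secondary one at C16 or the triisopropylsilyl ether.

Step 16
Reactants: 24 primary alcohol
Product: 25 C19 aldehyde
Conditions: Dess–Martin periodinane, NaHCO3, CH2Cl2, 0 °C → rt
Reagents that add atoms: none
Why: Dess–Martin oxidation of a neopentyl primary alcohol to an aldehyde that cannot enolise, its α-carbon C17 being quaternary.

Step 17
Reactants: 25 C19 aldehyde; 26 methyl 2-methyl-3-oxopentanoate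
Product: 28 δ-hydroxy-β-keto ester (diastereomer mixture), via dianion 27 (not isolated)
Conditions: 26, NaH, THF, 0 °C; n-BuLi, 0 °C; then 25, −78 → −40 °C
Reagents that add atoms: none
Why: Aldol addition of the β-keto ester dianion through its more reactive γ-carbon forms C19–C28; the three new stereocentres are all removed in the next two steps.

Step 18
Reactants: 28 δ-hydroxy-β-keto ester
Product: 29 β,δ-diketo ester
Conditions: Dess–Martin periodinane, NaHCO3, CH2Cl2, rt
Reagents that add atoms: none
Why: Dess–Martin oxidation of the secondary carbinol gives the triketide; the β-silyloxy group at C16 cannot be eliminated because C17 has no hydrogen.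

Step 19
Reactants: 29 β,δ-diketo ester
Product: 30 4-hydroxy-3,5-dimethyl-2H-pyran-2-one carrying the ring at C6
Conditions: DBU, toluene, rt → 50 °C
Reagents that add atoms: none
Why: Base-mediated enol lactonisation: the enol oxygen of the C19 ketone attacks the ester carbonyl in a six-membered acyl substitution and methanol is lost.

Step 20
Reactants: 30 hydroxypyranone
Product: 31 2-methoxy-3,5-dimethyl-4H-pyran-4-one carrying the ring at C6
Conditions: MeOTf, CH2Cl2, 0 °C → rt
Reagents that add atoms: methyl trifluoromethanesulfonate, COS(=O)(=O)C(F)(F)F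
Why: A hard methylating agent alkylates the neutral 4-hydroxy-2-pyranone at the lactone carbonyl oxygen, and loss of the hydroxyl proton then gives the α-methoxy-γ-pyrone (regioselective O-methylation).

Step 21
Reactants: 31 methoxypyrone with C16 triethylsilyl ether
Product: 32 C16 allylic alcohol
Conditions: HF·pyridine, pyridine, THF, 0 °C → rt
Reagents that add atoms: none
Why: Buffered fluoride desilylation should cleave the triethylsilyl ether while the far more robust triisopropylsilyl ether at C3 stays.

Step 22
Reactants: 32 C16 allylic alcohol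
Product: 34 cyclohexa-1,3-diene (C3 still silyl-protected), via allylic mesylate 33 (not isolated)
Conditions: MsCl, Et3N, CH2Cl2, 0 °C; then DBU, toluene, 60 °C
Reagents that add atoms: none
Why: 1,4-Elimination of an allylic sulfonate: the mesylate ionises to the C16–C14–C13 allyl cation (or its allylic chloride) and base removes the only adjacent proton, C11–H, because C17 is quaternary, giving the C11=C13–C14=C16 diene.

Step 23
Reactants: 34 silyl-protected diene
Product: 35 C3 alcohol
Conditions: Bu4NF, AcOH, THF, rt → 40 °C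
Reagents that add atoms: none
Why: Buffered fluoride cleavage of the secondary triisopropylsilyl ether; no base-sensitive stereocentre is present at the alcohol stage.

Step 24
Reactants: 35 C3 alcohol
Product: 36 target (CNP0301958.2)
Conditions: Dess–Martin periodinane, NaHCO3, CH2Cl2, 0 °C
Reagents that add atoms: none
Why: Buffered Dess–Martin oxidation gives the β,γ-unsaturated ketone under near-neutral conditions, so the now epimerisable C5 and the diene should be left intact.

Compound list
1 | (E)-2-methylpent-2-enal | CC/C=C(\C)C=O | starting material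
2 | (1E,3E)-triethyl[(2-methylpenta-1,3-dien-1-yl)oxy]silane | C/C=C/C(C)=C/O[Si](CC)(CC)CC | intermediate
3 | 3-methylfuran-2-carboxylic acid | Cc1ccoc1C(O)=O | starting material
4 | 5-hydroxy-3-methylfuran-2(5H)-one (racemic hemiacetal) | CC1=CC(O)OC1=O | intermediate
5 | (+)-menthol, (1S,2R,5S)-5-methyl-2-(propan-2-yl)cyclohexan-1-ol | CC(C)[C@H]1CC[C@H](C)C[C@@H]1O | starting material
6 | (5S)-3-methyl-5-{[(1S,2R,5S)-5-methyl-2-(propan-2-yl)cyclohexyl]oxy}furan-2(5H)-one | CC1=C[C@@H](O[C@H]2C[C@@H](C)CC[C@@H]2C(C)C)OC1=O | intermediate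
7 | (3S,3aS,4S,7R,7aS)-4,6,7a-trimethyl-3-{[(1S,2R,5S)-5-methyl-2-(propan-2-yl)cyclohexyl]oxy}-7-(triethylsilyloxy)-3a,4,7,7a-tetrahydroisobenzofuran-1(3H)-one (endo adduct) | O=C1O[C@H](O[C@H]3C[C@@H](C)CC[C@@H]3C(C)C)[C@H]2[C@@H](C)C=C(C)[C@@H](O[Si](CC)(CC)CC)[C@@]12C | intermediate
8 | [1,3,5-trimethyl-6-(triethylsilyloxy)cyclohex-4-ene-1,2-diyl]dimethanol, configuration as in 7 (both CH2OH groups, the C3 methyl and the silyloxy group cis; the C1 methyl trans) | OC[C@H]1[C@@H](C)C=C(C)[C@@H](O[Si](CC)(CC)CC)[C@@]1(C)CO | intermediate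
9 | lactol from oxidation of the C8 carbinol of 8 and closure by the C19 hydroxyl (anomer mixture) | OC1[C@H]2[C@@H](C)C=C(C)[C@@H](O[Si](CC)(CC)CC)[C@@]2(C)CO1 | intermediate
10 | cis-fused 3a,5,7-trimethyl-4-(triethylsilyloxy)-3a,4,7,7a-tetrahydroisobenzofuran-1(3H)-one (C8 carbonyl, C19 as OCH2; silyloxy and C7 methyl on the face of the lactone ring, 3a-methyl on the other) | O=C1[C@H]2[C@@H](C)C=C(C)[C@@H](O[Si](CC)(CC)CC)[C@@]2(C)CO1 | intermediate
11 | (S)-4-benzyl-3-propanoyl-1,3-oxazolidin-2-one | CCC(=O)N1[C@@H](Cc2ccccc2)COC1=O | starting material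
12 | propanal | CCC=O | starting material
13 | (Z)-dibutylboron enolate of 11 | C/C=C(\OB(CCCC)CCCC)N1[C@@H](Cc2ccccc2)COC1=O | intermediate
14 | (S)-4-benzyl-3-[(2S,3R)-3-hydroxy-2-methylpentanoyl]-1,3-oxazolidin-2-one | CC[C@@H](O)[C@H](C)C(=O)N1[C@@H](Cc2ccccc2)COC1=O | intermediate
15 | (S)-4-benzyl-3-[(2S,3R)-2-methyl-3-(triisopropylsilyloxy)pentanoyl]-1,3-oxazolidin-2-one | CC[C@@H](O[Si](C(C)C)(C(C)C)C(C)C)[C@H](C)C(=O)N1[C@@H](Cc2ccccc2)COC1=O | intermediate
16 | (2R,3R)-2-methyl-3-(triisopropylsilyloxy)pentan-1-ol | CC[C@@H](O[Si](C(C)C)(C(C)C)C(C)C)[C@H](C)CO | intermediate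
17 | {[(3R,4S)-5-iodo-4-methylpentan-3-yl]oxy}tri(propan-2-yl)silane | CC[C@@H](O[Si](C(C)C)(C(C)C)C(C)C)[C@H](C)CI | intermediate
18 | primary alkyllithium from 17 (iodine replaced by lithium) | CC[C@@H](O[Si](C(C)C)(C(C)C)C(C)C)[C@H](C)C[Li] | intermediate
19 | (3R,4R)-1-[2-(hydroxymethyl)-2,4,6-trimethyl-3-(triethylsilyloxy)cyclohex-4-en-1-yl]-3-methyl-4-(triisopropylsilyloxy)hexan-1-one, ring configuration as in 8 | CC[C@@H](O[Si](C(C)C)(C(C)C)C(C)C)[C@H](C)CC(=O)[C@H]1[C@@H](C)C=C(C)[C@@H](O[Si](CC)(CC)CC)[C@@]1(C)CO | intermediate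
20 | C19 triethylsilyl ether of 19 | CC[C@@H](O[Si](C(C)C)(C(C)C)C(C)C)[C@H](C)CC(=O)[C@H]1[C@@H](C)C=C(C)[C@@H](O[Si](CC)(CC)CC)[C@@]1(C)CO[Si](CC)(CC)CC | intermediate
21 | potassium (Z)-enolate of 20 (oxygen cis to C5 across C8=C7) | CC[C@@H](O[Si](C(C)C)(C(C)C)C(C)C)[C@H](C)/C=C(\[O-])[C@H]1[C@@H](C)C=C(C)[C@@H](O[Si](CC)(CC)CC)[C@@]1(C)CO[Si](CC)(CC)CC.[K+] | intermediate
22 | (Z)-enol triflate of 20: C8(OTf)=C7H with the triflate cis to C5 | CC[C@@H](O[Si](C(C)C)(C(C)C)C(C)C)[C@H](C)/C=C(\OS(=O)(=O)C(F)(F)F)[C@H]1[C@@H](C)C=C(C)[C@@H](O[Si](CC)(CC)CC)[C@@]1(C)CO[Si](CC)(CC)CC | intermediate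
23 | ring of 20 carrying on C10 the (2E,4R,5R)-4-methyl-5-(triisopropylsilyloxy)hept-2-en-2-yl chain; C16 and C19 as triethylsilyl ethers | CC[C@@H](O[Si](C(C)C)(C(C)C)C(C)C)[C@H](C)/C=C(\C)[C@H]1[C@@H](C)C=C(C)[C@@H](O[Si](CC)(CC)CC)[C@@]1(C)CO[Si](CC)(CC)CC | intermediate
24 | 23 with the C19 hydroxyl free | CC[C@@H](O[Si](C(C)C)(C(C)C)C(C)C)[C@H](C)/C=C(\C)[C@H]1[C@@H](C)C=C(C)[C@@H](O[Si](CC)(CC)CC)[C@@]1(C)CO | intermediate
25 | C19 aldehyde from 24 | CC[C@@H](O[Si](C(C)C)(C(C)C)C(C)C)[C@H](C)/C=C(\C)[C@H]1[C@@H](C)C=C(C)[C@@H](O[Si](CC)(CC)CC)[C@@]1(C)C=O | intermediate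
26 | methyl 2-methyl-3-oxopentanoate | CCC(=O)C(C)C(=O)OC | starting material
27 | sodium lithium dianion of 26 (deprotonated at C2 and C4) | C[CH-]C(=O)[C-](C)C(=O)OC.[Na+].[Li+] | intermediate
28 | methyl 5-hydroxy-2,4-dimethyl-3-oxopentanoate carrying the C17 ring carbon of 25 at C5 (diastereomer mixture) | CC[C@@H](O[Si](C(C)C)(C(C)C)C(C)C)[C@H](C)/C=C(\C)[C@H]1[C@@H](C)C=C(C)[C@@H](O[Si](CC)(CC)CC)[C@@]1(C)C(O)C(C)C(=O)C(C)C(=O)OC | intermediate
29 | methyl 2,4-dimethyl-3,5-dioxopentanoate carrying the C17 ring carbon at C5 | CC[C@@H](O[Si](C(C)C)(C(C)C)C(C)C)[C@H](C)/C=C(\C)[C@H]1[C@@H](C)C=C(C)[C@@H](O[Si](CC)(CC)CC)[C@@]1(C)C(=O)C(C)C(=O)C(C)C(=O)OC | intermediate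
30 | 4-hydroxy-3,5-dimethyl-2H-pyran-2-one carrying the C17 ring carbon at C6 | CC[C@@H](O[Si](C(C)C)(C(C)C)C(C)C)[C@H](C)/C=C(\C)[C@H]1[C@@H](C)C=C(C)[C@@H](O[Si](CC)(CC)CC)[C@@]1(C)C1=C(C)C(O)=C(C)C(=O)O1 | intermediate
31 | 2-methoxy-3,5-dimethyl-4H-pyran-4-one carrying the C17 ring carbon at C6 (C16 triethylsilyl ether, C3 triisopropylsilyl ether) | CC[C@@H](O[Si](C(C)C)(C(C)C)C(C)C)[C@H](C)/C=C(\C)[C@H]1[C@@H](C)C=C(C)[C@@H](O[Si](CC)(CC)CC)[C@@]1(C)c1oc(OC)c(C)c(=O)c1C | intermediate
32 | 31 with the C16 hydroxyl free (allylic alcohol, cis to the C11 methyl and the pyrone) | CC[C@@H](O[Si](C(C)C)(C(C)C)C(C)C)[C@H](C)/C=C(\C)[C@H]1[C@@H](C)C=C(C)[C@@H](O)[C@@]1(C)c1oc(OC)c(C)c(=O)c1C | intermediate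
33 | C16 methanesulfonate of 32 | CC[C@@H](O[Si](C(C)C)(C(C)C)C(C)C)[C@H](C)/C=C(\C)[C@H]1[C@@H](C)C=C(C)[C@@H](OS(C)(=O)=O)[C@@]1(C)c1oc(OC)c(C)c(=O)c1C | intermediate
34 | 2-methoxy-3,5-dimethyl-6-{(1R,6S)-1,3,5-trimethyl-6-[(2E,4R,5R)-4-methyl-5-(triisopropylsilyloxy)hept-2-en-2-yl]cyclohexa-2,4-dien-1-yl}-4H-pyran-4-one | CC[C@@H](O[Si](C(C)C)(C(C)C)C(C)C)[C@H](C)/C=C(\C)[C@H]1C(C)=CC(C)=C[C@@]1(C)c1oc(OC)c(C)c(=O)c1C | intermediate
35 | 6-{(1R,6S)-6-[(2E,4R,5R)-5-hydroxy-4-methylhept-2-en-2-yl]-1,3,5-trimethylcyclohexa-2,4-dien-1-yl}-2-methoxy-3,5-dimethyl-4H-pyran-4-one | CC[C@@H](O)[C@H](C)/C=C(\C)[C@H]1C(C)=CC(C)=C[C@@]1(C)c1oc(OC)c(C)c(=O)c1C | intermediate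
36 | 2-methoxy-3,5-dimethyl-6-{(1R,6S)-1,3,5-trimethyl-6-[(2E,4R)-4-methyl-5-oxohept-2-en-2-yl]cyclohexa-2,4-dien-1-yl}-4H-pyran-4-one (CNP0301958.2) | CCC(=O)[C@H](C)/C=C(\C)[C@H]1C(C)=CC(C)=C[C@@]1(C)c1oc(OC)c(C)c(=O)c1C | target

Total step count: 24. Longest linear sequence: 19 steps (steps 2–6 and 11–24, from 3).

Steps most likely to fail

Step 4. The cycloaddition may stall: the α-methyl group and the 1,2,4-trisubstituted diene slow bond formation at the future quaternary C17, so oligomerisation or hydrolysis of the dienol ether can overtake it. Lack of conversion is the larger danger, erosion of facial control the smaller. The fallback sets out from 2 and exchanges the chiral butenolide for the much more electrophilic cis-locked dienophile 3-methylfuran-2,5-dione (citraconic anhydride). Warming the two in toluene at 60–80 °C should give the racemic endo anhydride adduct F1, the silyloxy terminus again bonding to the methyl-bearing carbon. NaBH4 in THF at 0 °C, which as a rule attacks unsymmetrical succinic-type anhydrides at the carbonyl next to the more substituted carbon, should reduce C19 and give lactone 10 together with the enantiomeric lactone F2 as a racemate. Addition of the enantiopure alkyllithium 18 as in step 11 would then give 19 and the diastereomeric hydroxy ketone F3 built on the mirror-image ring. Their chromatographic separation serves as the resolution, at the cost of half the material, and the route is rejoined at 19.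

Step 22. The ionisation-driven 1,4-elimination may be diverted: the hindered mesylate may return chloride without eliminating, the allyl cation next to the quaternary centre may undergo skeletal shifts, or the new diene may migrate under the acid formed. The fallback sets out from 32 and avoids any cation. Dess–Martin oxidation should give the enone F4, whose only enolisable position is C11–H because C17 is quaternary. γ-Deprotonation with KN(SiMe3)2 and O-sulfonylation with PhNTf2 should then give the dienyl triflate F5. Reduction with Pd(OAc)2, PPh3, HCO2H and Bu3N in DMF at 60 °C would replace the triflate by hydrogen and return the route at 34.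

Step 17. Addition of the secondary carbanion terminus of the dianion to the neopentyl aldehyde may be too slow, since the aldehyde is flanked by the silyloxy-bearing C16 and the side-chain-bearing C10, and proton transfer on warming would then simply return the aldehyde. The fallback sets out from 25 and builds the chain in two smaller pieces. EtMgBr with CeCl3 in THF at −78 °C should add to the aldehyde to give the secondary alcohol F6, and Dess–Martin oxidation the ethyl ketone F7. Soft enolisation of this ketone (MgBr2·OEt2, i-Pr2NEt, CH2Cl2) and C-acylation at its methylene with methyl 3-chloro-2-methyl-3-oxopropanoate would give the β,δ-diketo ester, which is 29, where the route is rejoined.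

Further compounds
F1 | step 4 | racemic cis-fused 4,6,7a-trimethyl-7-(triethylsilyloxy)-3a,4,7,7a-tetrahydroisobenzofuran-1,3-dione, endo adduct (one enantiomer drawn) | O=C1[C@H]2[C@@H](C)C=C(C)[C@@H](O[Si](CC)(CC)CC)[C@@]2(C)C(=O)O1
F2 | step 4 | enantiomer of lactone 10 (formed with 10 as the racemate) | O=C1[C@@H]2[C@H](C)C=C(C)[C@H](O[Si](CC)(CC)CC)[C@]2(C)CO1
F3 | step 4 | diastereomer of 19 built on the enantiomeric ring | CC[C@@H](O[Si](C(C)C)(C(C)C)C(C)C)[C@H](C)CC(=O)[C@@H]1[C@H](C)C=C(C)[C@H](O[Si](CC)(CC)CC)[C@]1(C)CO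
F4 | step 22 | C16 enone from oxidation of 32 | CC[C@@H](O[Si](C(C)C)(C(C)C)C(C)C)[C@H](C)/C=C(\C)[C@H]1[C@@H](C)C=C(C)C(=O)[C@@]1(C)c1oc(OC)c(C)c(=O)c1C
F5 | step 22 | C16 dienyl triflate (C11=C13 and C14=C16, triflate on C16) | CC[C@@H](O[Si](C(C)C)(C(C)C)C(C)C)[C@H](C)/C=C(\C)[C@H]1C(C)=CC(C)=C(OS(=O)(=O)C(F)(F)F)[C@@]1(C)c1oc(OC)c(C)c(=O)c1C
F6 | step 17 | C19 secondary alcohol from ethyl addition to 25 (epimer mixture at C19) | CC[C@@H](O[Si](C(C)C)(C(C)C)C(C)C)[C@H](C)/C=C(\C)[C@H]1[C@@H](C)C=C(C)[C@@H](O[Si](CC)(CC)CC)[C@@]1(C)C(O)CC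
F7 | step 17 | C19 ethyl ketone | CC[C@@H](O[Si](C(C)C)(C(C)C)C(C)C)[C@H](C)/C=C(\C)[C@H]1[C@@H](C)C=C(C)[C@@H](O[Si](CC)(CC)CC)[C@@]1(C)C(=O)CC
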